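**Retrosynthetic overview**
1. 43 ⇒ C8 alcohol 41 + (2S,3S)-epoxyangelic acid 33, joined last by Yamaguchi esterification.
2. Carbocycle and lactone ⇒ bromo aldehyde 38. An intramolecular Nozaki–Hiyama allylation forms C6–C7 (ten-membered ring), and the C6 alkoxide then closes on C12.
3. 38 ⇒ Ni/Cr coupling at C9–C10 of West iodoenoate 17 (C1–C6, C10, C14, C15) with East aldehyde 29 (C7–C9, C11–C13).
4. 17 ⇒ (Z)-enynol 1 (Sharpless: 4,5-oxirane), Evans chloroacetate aldol and ring closure (2,3-cis-oxirane), iodo-Wittig. 29 ⇒ D-glycerate 18 + methyl propiolate 24. 33 ⇒ angelic acid 30 (Sharpless).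
5. Ring order: 4,5-oxirane → 2,3-oxirane (side-chain oxirane made separately) → ten-membered carbocycle → γ-lactone.

Assumption: germacrane numbering (ring C1–C10, lactone C11–C13, ester carbon C14, methyl C15) is used for all intermediates, and carbinol C7 of 26–37 is carried as a mixture of epimers because it becomes sp2 in step 26.

**West fragment**

Step 1
Reactants: 1 (2Z)-3-methylpent-2-en-4-yn-1-ol
Product: 2 [(2R,3S)-3-ethynyl-3-methyloxiran-2-yl]methanol
Conditions: Ti(OiPr)4 (10 mol %), D-(−)-DIPT (12 mol %), t-BuOOH, 4 Å MS, CH2Cl2, −20 °C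
Reagents that add atoms: tert-butyl hydroperoxide, CC(C)(C)OO
Why: Katsuki–Sharpless asymmetric epoxidation, in which the D-(−)-tartrate/Ti complex delivers oxygen to the face that makes C5 R (2R in 2) and the Z geometry of 1 is kept, so C3 and C6 are cis on the oxirane (sets C4 and C5).

Step 2
Reactants: 2 [(2R,3S)-3-ethynyl-3-methyloxiran-2-yl]methanol
Product: 3 tert-butyl{[(2R,3S)-3-ethynyl-3-methyloxiran-2-yl]methoxy}dimethylsilane
Conditions: TBSCl, imidazole, CH2Cl2, 0 °C → rt
Reagents that add atoms: tert-butyldimethylsilyl chloride, C[Si](C)(Cl)C(C)(C)C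
Why: Standard imidazole-promoted silylation of the only hydroxyl group, touching no stereocentre.

Step 3
Reactants: 3 tert-butyl{[(2R,3S)-3-ethynyl-3-methyloxiran-2-yl]methoxy}dimethylsilane
Product: 4 tert-butyl{[(2R,3S)-3-ethenyl-3-methyloxiran-2-yl]methoxy}dimethylsilane
Conditions: H2 (1 atm), Lindlar catalyst, quinoline, EtOAc, rt
Reagents that add atoms: none
Why: Lindlar semihydrogenation stops at the alkene on the poisoned catalyst and leaves the oxirane and silyl ether intact.

Step 4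
Reactants: 4 tert-butyl{[(2R,3S)-3-ethenyl-3-methyloxiran-2-yl]methoxy}dimethylsilane
Product: 6 (2R,3R)-3-({[tert-butyl(dimethyl)silyl]oxy}methyl)-2-methyloxirane-2-carbaldehyde, via secondary ozonide 5 (not isolated)
Conditions: O3, CH2Cl2, −78 °C; Me2S, −78 °C → rt
Reagents that add atoms: ozone, [O-][O+]=O
Why: Ozonolysis (Criegee mechanism) with reductive work-up cleaves the only C=C bond and leaves C3 as an aldehyde on quaternary C4, which cannot epimerise.

Step 5
Reactants: 7 (4R)-4-benzyl-1,3-oxazolidin-2-one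
Product: 9 (4R)-4-benzyl-3-(chloroacetyl)-1,3-oxazolidin-2-one, via lithium salt of the oxazolidinone 8 (not isolated)
Conditions: n-BuLi, THF, −78 °C; ClCH2COCl, −78 → 0 °C
Reagents that add atoms: chloroacetyl chloride, O=C(Cl)CCl
Why: N-acylation of the lithiated Evans auxiliary by the acid chloride, with the benzyl stereocentre untouched.

Step 6
Reactants: 9 (4R)-4-benzyl-3-(chloroacetyl)-1,3-oxazolidin-2-one; 6 (2R,3R)-3-({[tert-butyl(dimethyl)silyl]oxy}methyl)-2-methyloxirane-2-carbaldehyde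
Product: 11 (4R)-4-benzyl-3-{(2R,3S)-2-chloro-3-hydroxy-3-[(2S,3R)-3-({[tert-butyl(dimethyl)silyl]oxy}methyl)-2-methyloxiran-2-yl]propanoyl}-1,3-oxazolidin-2-one, via (Z)-dibutylboron enolate 10 (not isolated)
Conditions: Bu2BOTf, Et3N, CH2Cl2, −78 → 0 °C; 6, −78 → 0 °C; pH 7 buffer, MeOH, H2O2, 0 °C
Reagents that add atoms: none
Why: Evans syn-aldol through the Zimmerman–Traxler chair of the Z-boron enolate, where the (R)-benzyl auxiliary dictates 2R,3S, giving the C3–O configuration of the target and a C2–Cl syn to it.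

Step 7
Reactants: 11 syn-chlorohydrin imide
Product: 12 methyl (2S,3R)-3-[(2R,3R)-3-({[tert-butyl(dimethyl)silyl]oxy}methyl)-2-methyloxiran-2-yl]oxirane-2-carboxylate
Conditions: K2CO3, MeOH, 0 °C
Reagents that add atoms: methanol, CO
Why: Darzens-type closure in which the C3 alkoxide displaces chloride from the back (inversion at C2, syn-chlorohydrin → cis-oxirane), faster than retro-aldol, while methoxide cleaves the imide and frees the auxiliary.

Step 8
Reactants: 12 methyl cis-glycidate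
Product: 14 (2S,3R)-3-[(2R,3R)-3-({[tert-butyl(dimethyl)silyl]oxy}methyl)-2-methyloxiran-2-yl]oxirane-2-carbaldehyde, via diisobutylaluminium hemiacetal 13 (not isolated)
Conditions: i-Bu2AlH (1.05 equiv), CH2Cl2, −78 °C; aq. Rochelle salt
Reagents that add atoms: none
Why: DIBAL-H partial reduction, whose tetrahedral aluminium hemiacetal survives at −78 °C and collapses only on work-up, so the aldehyde is not over-reduced and no stereocentre changes.

Step 9
Reactants: 15 methyl (triphenyl-λ5-phosphanylidene)acetate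
Product: 16 methyl iodo(triphenyl-λ5-phosphanylidene)acetate
Conditions: I2, K2CO3, MeOH, 0 °C
Reagents that add atoms: iodine, II
Why: Electrophilic iodination of the stabilised ylide followed by deprotonation of the iodophosphonium salt gives the isolable iodo ylide.

Step 10
Reactants: 14 bis-epoxy aldehyde; 16 methyl iodo(triphenyl-λ5-phosphanylidene)acetate
Product: 17 methyl (2Z)-2-iodo-3-{(2R,3R)-3-[(2R,3R)-3-({[tert-butyl(dimethyl)silyl]oxy}methyl)-2-methyloxiran-2-yl]oxiran-2-yl}prop-2-enoate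
Conditions: CH2Cl2, rt
Reagents that add atoms: none
Why: Wittig olefination with a stabilised ylide places C2 trans to the ester, giving the (Z)-α-iodoenoate (about 8:1, minor isomer removed), which is the geometry needed for C1=C10.

**East fragment**

Step 11
Reactants: 18 methyl (4R)-2,2-dimethyl-1,3-dioxolane-4-carboxylate
Product: 19 methyl (2R)-2,3-dihydroxypropanoate
Conditions: AcOH/H2O 4:1, rt
Reagents that add atoms: none
Why: Acid hydrolysis of the ketal at the ketal carbon leaves the C8 stereocentre untouched.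

Step 12
Reactants: 19 methyl (2R)-2,3-dihydroxypropanoate
Product: 20 methyl (2R)-2-hydroxy-3-[(triethylsilyl)oxy]propanoate
Conditions: Et3SiCl (1.0 equiv), imidazole, CH2Cl2, −20 °C
Reagents that add atoms: chlorotriethylsilane, CC[Si](Cl)(CC)CC
Why: Chemoselective silylation, since the primary hydroxyl reacts much faster than the hindered, less nucleophilic α-hydroxy ester hydroxyl.

Step 13
Reactants: 20 methyl (2R)-2-hydroxy-3-[(triethylsilyl)oxy]propanoate
Product: 21 methyl (2R)-2-{[tert-butyl(dimethyl)silyl]oxy}-3-[(triethylsilyl)oxy]propanoate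
Conditions: TBSOTf, 2,6-lutidine, CH2Cl2, 0 °C
Reagents that add atoms: tert-butyldimethylsilyl triflate, C[Si](C)(OS(=O)(=O)C(F)(F)F)C(C)(C)C
Why: Silyl triflate silylation with a hindered, non-nucleophilic base protects O8 without enolising the ester.

Step 14
Reactants: 21 methyl (2R)-2-{[tert-butyl(dimethyl)silyl]oxy}-3-[(triethylsilyl)oxy]propanoate
Product: 23 (2R)-2-{[tert-butyl(dimethyl)silyl]oxy}-3-[(triethylsilyl)oxy]propanal, via diisobutylaluminium hemiacetal 22 (not isolated)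
Conditions: i-Bu2AlH (1.05 equiv), toluene, −78 °C; aq. Rochelle salt
Reagents that add atoms: none
Why: DIBAL-H partial reduction of an α-silyloxy ester stops at the stable tetrahedral intermediate, and the aldehyde (C7) is released on work-up without racemising C8.

Step 15
Reactants: 23 (2R)-2-{[tert-butyl(dimethyl)silyl]oxy}-3-[(triethylsilyl)oxy]propanal; 24 methyl prop-2-ynoate
Product: 26 methyl (4R)-4-{[tert-butyl(dimethyl)silyl]oxy}-3-hydroxy-2-methylidene-5-[(triethylsilyl)oxy]pentanoate (C7 epimers), via methyl 2-(diisobutylalumanyl)prop-2-enoate 25 (not isolated)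
Conditions: i-Bu2AlH, HMPA, THF, 0 °C; 24, 0 °C; 23, 0 °C → rt
Reagents that add atoms: none
Why: Vinylalumination, in which hydroalumination of the ynoate gives the α-alanyl acrylate that adds to the aldehyde as a Baylis–Hillman equivalent under non-basic conditions; C7 forms as a Felkin-biased epimer mixture that is harmless because C7 becomes sp2 in step 26.

Step 16
Reactants: 26 Baylis–Hillman-type alcohol
Product: 27 methyl (4R)-4-{[tert-butyl(dimethyl)silyl]oxy}-2-methylidene-3,5-bis[(triethylsilyl)oxy]pentanoate (C7 epimers)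
Conditions: Et3SiOTf, 2,6-lutidine, CH2Cl2, −78 → 0 °C
Reagents that add atoms: triethylsilyl triflate, CC[Si](CC)(CC)OS(=O)(=O)C(F)(F)F
Why: Silyl triflate silylation caps the hindered C7 hydroxyl, so no free OH can later lactonise or be acetylated.

Step 17
Reactants: 27 bis-TES ether
Product: 28 methyl (4R)-4-{[tert-butyl(dimethyl)silyl]oxy}-5-hydroxy-2-methylidene-3-[(triethylsilyl)oxy]pentanoate (C7 epimers)
Conditions: PPTS (cat.), MeOH/CH2Cl2 1:4, −10 °C
Reagents that add atoms: none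
Why: Acid-catalysed methanolysis under kinetic control, since a primary TES ether cleaves far faster than a secondary TES or TBS ether.

Step 18
Reactants: 28 primary alcohol
Product: 29 methyl (4S)-4-{[tert-butyl(dimethyl)silyl]oxy}-2-methylidene-5-oxo-3-[(triethylsilyl)oxy]pentanoate (C7 epimers)
Conditions: TEMPO (cat.), PhI(OAc)2, CH2Cl2, rt
Reagents that add atoms: none
Why: Oxoammonium (TEMPO) oxidation is base-free and stops at the aldehyde (C9), so C8 does not epimerise and no β-elimination occurs.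

**Side-chain acid**

Step 19
Reactants: 30 angelic acid, (2Z)-2-methylbut-2-enoic acid
Product: 31 (2Z)-2-methylbut-2-en-1-ol
Conditions: LiAlH4, Et2O, 0 °C
Reagents that add atoms: none
Why: Hydride reduction of the acid to the allylic alcohol leaves the trisubstituted alkene and its Z geometry unchanged.

Step 20
Reactants: 31 (2Z)-2-methylbut-2-en-1-ol
Product: 32 [(2R,3S)-2,3-dimethyloxiran-2-yl]methanol
Conditions: Ti(OiPr)4, D-(−)-DIPT, t-BuOOH, 4 Å MS, CH2Cl2, −20 °C
Reagents that add atoms: tert-butyl hydroperoxide, CC(C)(C)OO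
Why: Katsuki–Sharpless asymmetric epoxidation, where D-(−)-tartrate gives the 2R epoxy alcohol and the Z geometry fixes CH2OH and the C3 methyl cis (sets C2′ and C3′).

Step 21
Reactants: 32 [(2R,3S)-2,3-dimethyloxiran-2-yl]methanol
Product: 33 (2S,3S)-2,3-dimethyloxirane-2-carboxylic acid
Conditions: RuCl3·xH2O (cat.), NaIO4, MeCN/EtOAc/H2O, rt
Reagents that add atoms: water, O; sodium periodate (terminal oxidant for RuO4), [Na+].[O-]I(=O)(=O)=O
Why: Sharpless RuO4 oxidation takes the primary alcohol to the acid, and the quaternary C2′ cannot epimerise (only its descriptor changes).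

**Assembly**

Step 22
Reactants: 17 West (Z)-iodoenoate; 29 East aldehyde
Product: 34 6,7-seco alcohol: dimethyl 6,7-seco-germacra-1(10)E,11(13)-diene-12,14-dioate bearing the 2,3- and 4,5-cis-epoxides of the target, 6-OTBS, 7-OTES (epimers), 8-OTBS, free 9-OH (8,9-anti)
Conditions: CrCl2 (8 equiv), NiCl2 (1 mol %), DMSO/THF, rt
Reagents that add atoms: none
Why: Nozaki–Hiyama–Kishi coupling, in which Ni inserts into C–I with retention and the alkenyl-Cr(III) adds only to the aldehyde by polar Felkin–Anh attack anti to the C8–OTBS bond, giving the 8,9-anti carbinol (C9 as in the target) with C9 cis to C2.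

Step 23
Reactants: 34 6,7-seco alcohol
Product: 35 9-acetate of 34
Conditions: Ac2O, pyridine, DMAP (cat.), CH2Cl2, 0 °C
Reagents that add atoms: acetic anhydride, CC(=O)OC(C)=O
Why: DMAP-catalysed acetylation of the only free hydroxyl proceeds with retention at C9 and prevents silyl migration from O8.

Step 24
Reactants: 35 9-acetate
Product: 36 6,7-diol: 35 without the 6-TBS and 7-TES groups, 8-OTBS kept (C7 epimers)
Conditions: HF·pyridine, pyridine, THF, 0 °C
Reagents that add atoms: none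
Why: Buffered fluoride desilylation under kinetic control removes the primary TBS and secondary TES ethers well before the flanked secondary TBS ether, and both oxiranes are deactivated toward acid by their oxygenated or electron-poor neighbours.

Step 25
Reactants: 36 6,7-diol
Product: 37 6-aldehyde with free 7-OH (C7 epimers)
Conditions: TEMPO (cat.), PhI(OAc)2, CH2Cl2, rt
Reagents that add atoms: none
Why: TEMPO oxidation is selective for the primary alcohol over the hindered, electron-poor secondary allylic alcohol and gives the epoxy aldehyde without base.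

Step 26
Reactants: 37 hydroxy aldehyde
Product: 38 (7Z)-13-bromo aldehyde: C13H2Br–C11(CO2Me)=C7H–C8, 6-CHO, 8-OTBS, 9-OAc
Conditions: NBS, Me2S, CH2Cl2, −20 → 0 °C
Reagents that add atoms: N-bromosuccinimide, O=C1CCC(=O)N1Br
Why: Corey–Kim-type bromination, where the alkoxysulfonium salt of the Baylis–Hillman alcohol is opened by bromide in an SN2′ sense at C13 under neutral conditions, converging both C7 epimers to the (Z)-2-(bromomethyl)enoate.

Step 27
Reactants: 38 bromo aldehyde
Product: 40 8-O-TBS macrocyclic lactone, via ten-membered hydroxy ester 39 (not isolated)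
Conditions: CrCl2 (12 equiv), THF, 2 mM, syringe-pump addition, rt
Reagents that add atoms: none
Why: Intramolecular Nozaki–Hiyama (Barbier-type) allylation, in which Cr(II) inserts only into the allylic C–Br bond, the equilibrating allyl-Cr(III) adds through C7 in a chair transition state with C5 and C8 equatorial (6,7-anti, hence the trans-lactone), A(1,3) strain holds H8 in the alkene plane so C6 bonds anti to C9 (C6 and C7 set as in the target), the three cis units pre-fold the chain, and the Cr(III) alkoxide of 39 then closes on the C12 ester.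

Step 28
Reactants: 40 8-O-TBS macrocyclic lactone
Product: 41 8-alcohol (target skeleton with free 8-OH)
Conditions: HF·pyridine, THF, 0 °C → rt
Reagents that add atoms: none
Why: Acidic fluoride desilylation removes the last silyl ether without basic fluoride, which would attack the α-methylene lactone or move the C9 acetate.

Step 29
Reactants: 33 (2S,3S)-2,3-dimethyloxirane-2-carboxylic acid; 41 8-alcohol
Product: 43 target CNP0077535.3, via mixed 2,4,6-trichlorobenzoic anhydride 42 (not isolated)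
Conditions: 2,4,6-Cl3C6H2COCl, Et3N, toluene, rt; 41, DMAP, rt
Reagents that add atoms: none
Why: Yamaguchi esterification, in which DMAP attacks the less hindered acyl group of the mixed anhydride and transfers it to the hindered C8–OH with retention, and the acid has no α-hydrogen to epimerise.

**Compound list**
1 | (2Z)-3-methylpent-2-en-4-yn-1-ol | C#C/C(C)=C\CO | starting material
2 | [(2R,3S)-3-ethynyl-3-methyloxiran-2-yl]methanol | C#C[C@]1(C)O[C@@H]1CO | intermediate
3 | tert-butyl{[(2R,3S)-3-ethynyl-3-methyloxiran-2-yl]methoxy}dimethylsilane | C#C[C@]1(C)O[C@@H]1CO[Si](C)(C)C(C)(C)C | intermediate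
4 | tert-butyl{[(2R,3S)-3-ethenyl-3-methyloxiran-2-yl]methoxy}dimethylsilane | C=C[C@]1(C)O[C@@H]1CO[Si](C)(C)C(C)(C)C | intermediate
5 | secondary ozonide of 4 (1,2,4-trioxolane, epimers at the trioxolane carbon) | C1OOC(O1)[C@]1(C)O[C@@H]1CO[Si](C)(C)C(C)(C)C | intermediate
6 | (2R,3R)-3-({[tert-butyl(dimethyl)silyl]oxy}methyl)-2-methyloxirane-2-carbaldehyde | O=C[C@]1(C)O[C@@H]1CO[Si](C)(C)C(C)(C)C | intermediate
7 | (4R)-4-benzyl-1,3-oxazolidin-2-one | O=C1N[C@H](Cc2ccccc2)CO1 | starting material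
8 | lithium salt of 7 | [Li]N1[C@H](Cc2ccccc2)COC1=O | intermediate
9 | (4R)-4-benzyl-3-(chloroacetyl)-1,3-oxazolidin-2-one | O=C(CCl)N1[C@H](Cc2ccccc2)COC1=O | intermediate
10 | (Z)-dibutylboron enolate of 9 | Cl/C=C(\OB(CCCC)CCCC)N1[C@H](Cc2ccccc2)COC1=O | intermediate
11 | (4R)-4-benzyl-3-{(2R,3S)-2-chloro-3-hydroxy-3-[(2S,3R)-3-(TBSO-methyl)-2-methyloxiran-2-yl]propanoyl}-1,3-oxazolidin-2-one | O=C([C@H](Cl)[C@@H](O)[C@]1(C)O[C@@H]1CO[Si](C)(C)C(C)(C)C)N1[C@H](Cc2ccccc2)COC1=O | intermediate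
12 | methyl (2S,3R)-3-[(2R,3R)-3-(TBSO-methyl)-2-methyloxiran-2-yl]oxirane-2-carboxylate | COC(=O)[C@H]1O[C@H]1[C@]1(C)O[C@@H]1CO[Si](C)(C)C(C)(C)C | intermediate
13 | diisobutylaluminium hemiacetal of 12 | COC(O[Al](CC(C)C)CC(C)C)[C@H]1O[C@H]1[C@]1(C)O[C@@H]1CO[Si](C)(C)C(C)(C)C | intermediate
14 | (2S,3R)-3-[(2R,3R)-3-(TBSO-methyl)-2-methyloxiran-2-yl]oxirane-2-carbaldehyde | O=C[C@H]1O[C@H]1[C@]1(C)O[C@@H]1CO[Si](C)(C)C(C)(C)C | intermediate
15 | methyl (triphenyl-λ5-phosphanylidene)acetate | COC(=O)C=P(c1ccccc1)(c1ccccc1)c1ccccc1 | starting material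
16 | methyl iodo(triphenyl-λ5-phosphanylidene)acetate | COC(=O)C(I)=P(c1ccccc1)(c1ccccc1)c1ccccc1 | intermediate
17 | methyl (2Z)-2-iodo-3-{(2R,3R)-3-[(2R,3R)-3-(TBSO-methyl)-2-methyloxiran-2-yl]oxiran-2-yl}prop-2-enoate | I/C(C(=O)OC)=C\[C@H]1O[C@H]1[C@]1(C)O[C@@H]1CO[Si](C)(C)C(C)(C)C | intermediate
18 | methyl (4R)-2,2-dimethyl-1,3-dioxolane-4-carboxylate | COC(=O)[C@@H]1OC(C)(C)OC1 | starting material
19 | methyl (2R)-2,3-dihydroxypropanoate | COC(=O)[C@H](O)CO | intermediate
20 | methyl (2R)-2-hydroxy-3-[(triethylsilyl)oxy]propanoate | COC(=O)[C@H](O)CO[Si](CC)(CC)CC | intermediate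
21 | methyl (2R)-2-(TBSO)-3-(TESO)propanoate | COC(=O)[C@H](O[Si](C)(C)C(C)(C)C)CO[Si](CC)(CC)CC | intermediate
22 | diisobutylaluminium hemiacetal of 21 | COC(O[Al](CC(C)C)CC(C)C)[C@H](O[Si](C)(C)C(C)(C)C)CO[Si](CC)(CC)CC | intermediate
23 | (2R)-2-(TBSO)-3-(TESO)propanal | O=C[C@H](O[Si](C)(C)C(C)(C)C)CO[Si](CC)(CC)CC | intermediate
24 | methyl prop-2-ynoate | C#CC(=O)OC | starting material
25 | methyl 2-(diisobutylalumanyl)prop-2-enoate | C=C([Al](CC(C)C)CC(C)C)C(=O)OC | intermediate
26 | methyl (4R)-4-(TBSO)-3-hydroxy-2-methylidene-5-(TESO)pentanoate, C7 epimers | C=C(C(=O)OC)C(O)[C@H](O[Si](C)(C)C(C)(C)C)CO[Si](CC)(CC)CC | intermediate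
27 | methyl (4R)-4-(TBSO)-2-methylidene-3,5-bis(TESO)pentanoate, C7 epimers | C=C(C(=O)OC)C(O[Si](CC)(CC)CC)[C@H](O[Si](C)(C)C(C)(C)C)CO[Si](CC)(CC)CC | intermediate
28 | methyl (4R)-4-(TBSO)-5-hydroxy-2-methylidene-3-(TESO)pentanoate, C7 epimers | C=C(C(=O)OC)C(O[Si](CC)(CC)CC)[C@H](O[Si](C)(C)C(C)(C)C)CO | intermediate
29 | methyl (4S)-4-(TBSO)-2-methylidene-5-oxo-3-(TESO)pentanoate, C7 epimers | C=C(C(=O)OC)C(O[Si](CC)(CC)CC)[C@H](O[Si](C)(C)C(C)(C)C)C=O | intermediate
30 | angelic acid, (2Z)-2-methylbut-2-enoic acid | C/C=C(/C)C(=O)O | starting material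
31 | (2Z)-2-methylbut-2-en-1-ol | C/C=C(/C)CO | intermediate
32 | [(2R,3S)-2,3-dimethyloxiran-2-yl]methanol | OC[C@@]1(C)O[C@H]1C | intermediate
33 | (2S,3S)-2,3-dimethyloxirane-2-carboxylic acid | OC(=O)[C@@]1(C)O[C@H]1C | intermediate
34 | 6,7-seco alcohol (6-OTBS, 7-OTES epimers, 8-OTBS, 9-OH, bis-epoxide, 1(10)E) | C=C(C(=O)OC)C(O[Si](CC)(CC)CC)[C@H](O[Si](C)(C)C(C)(C)C)[C@H](O)/C(C(=O)OC)=C\[C@H]1O[C@H]1[C@]1(C)O[C@@H]1CO[Si](C)(C)C(C)(C)C | intermediate
35 | 9-acetate of 34 | C=C(C(=O)OC)C(O[Si](CC)(CC)CC)[C@H](O[Si](C)(C)C(C)(C)C)[C@H](OC(C)=O)/C(C(=O)OC)=C\[C@H]1O[C@H]1[C@]1(C)O[C@@H]1CO[Si](C)(C)C(C)(C)C | intermediate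
36 | 6,7-diol (8-OTBS, 9-OAc), C7 epimers | C=C(C(=O)OC)C(O)[C@H](O[Si](C)(C)C(C)(C)C)[C@H](OC(C)=O)/C(C(=O)OC)=C\[C@H]1O[C@H]1[C@]1(C)O[C@@H]1CO | intermediate
37 | 6-aldehyde with free 7-OH, C7 epimers | C=C(C(=O)OC)C(O)[C@H](O[Si](C)(C)C(C)(C)C)[C@H](OC(C)=O)/C(C(=O)OC)=C\[C@H]1O[C@H]1[C@]1(C)O[C@@H]1C=O | intermediate
38 | (7Z)-13-bromo 6-aldehyde | BrC/C(C(=O)OC)=C\[C@H](O[Si](C)(C)C(C)(C)C)[C@H](OC(C)=O)/C(C(=O)OC)=C\[C@H]1O[C@H]1[C@]1(C)O[C@@H]1C=O | intermediate
39 | ten-membered hydroxy ester, C6 and C7 configured as in the target (formed as its Cr(III) alkoxide, drawn protonated) | COC(=O)C(=C)[C@@H]1[C@H](O[Si](C)(C)C(C)(C)C)[C@H](OC(C)=O)/C(C(=O)OC)=C\[C@H]2O[C@H]2[C@]2(C)O[C@@H]2[C@H]1O | intermediate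
40 | 8-O-TBS macrocyclic lactone (target with OTBS in place of the C8 ester) | C=C1C(=O)O[C@H]2[C@H]1[C@H](O[Si](C)(C)C(C)(C)C)[C@H](OC(C)=O)/C(C(=O)OC)=C\[C@H]1O[C@H]1[C@]1(C)O[C@H]21 | intermediate
41 | 8-alcohol | C=C1C(=O)O[C@H]2[C@H]1[C@H](O)[C@H](OC(C)=O)/C(C(=O)OC)=C\[C@H]1O[C@H]1[C@]1(C)O[C@H]21 | intermediate
42 | (2S,3S)-2,3-dimethyloxirane-2-carboxylic 2,4,6-trichlorobenzoic anhydride | O=C(OC(=O)c1c(Cl)cc(Cl)cc1Cl)[C@@]1(C)O[C@H]1C | intermediate
43 | CNP0077535.3 | C=C1C(=O)O[C@H]2[C@H]1[C@H](OC(=O)[C@@]1(C)O[C@H]1C)[C@H](OC(C)=O)/C(C(=O)OC)=C\[C@H]1O[C@H]1[C@]1(C)O[C@H]21 | target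

**Totals**
Total step count: 29. Longest linear sequence: 16 steps (1-2-3-4-6-7-8-10, then 22–29; the line 11–18, then 22–29, is equally long).

**Three steps most likely to fail**

(i) Ring closure, step 27. The cis-substituted epoxy aldehyde has its own Felkin bias, which opposes the face required by the chair/A(1,3) model. Oligomers or 1,4-loss of the C8 silyloxy group may also compete. The fallback forms C6–C7 between the fragments and closes the ring at C9–C10 instead; it sets out from 17 and 26 and returns at 40.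
- HF·pyridine frees the West alcohol F1, and TEMPO/PhI(OAc)2 gives the West epoxy aldehyde F2. NBS/Me2S converts 26 into the East (Z)-allyl bromide F3.
- Indium powder in DMF joins F2 and F3 to the 6-epi hydroxy ester F4. All three biases favour this isomer: the Z-allylindium chair gives 6,7-syn, attack is Felkin with respect to C5, and C6 bonds anti to C9.
- Tf2O/pyridine forms the C6 triflate F5, which is not isolated. The ester carbonyl displaces the triflate with inversion and loses its methyl group to pyridine, giving the trans-lactone F6 with the required 6S centre.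
- Swern conditions oxidise the primary TES ether directly to the C9 aldehyde F7. CrCl2/cat. NiCl2 at high dilution then closes C9–C10 to the macrocyclic 9-alcohol F8 (Felkin, 8,9-anti), and Ac2O/pyridine gives 40.

(ii) Fragment coupling, step 22. The α-ester alkenylchromium may lose its geometry, the hindered partners may couple slowly, and the Felkin ratio at C9 may be modest. The fallback joins the fragments by olefination at C1=C10 instead of addition at C9–C10; it sets out from 29 and 14 and returns at 34.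
- A TMSOTf-catalysed Mukaiyama aldol of 29 with the trimethylsilyl ketene acetal of trimethyl phosphonoacetate (Felkin, silyl transfer) gives the β-silyloxy phosphonate F9.
- A Masamune–Roush Horner–Wadsworth–Emmons reaction (LiCl, DBU) of F9 with 14 gives the 9-O-TMS enoate F10, with C2 trans to the ester. Citric acid in MeOH removes only the TMS group to give 34.

(iii) Chloroacetate aldol, step 6. Aldehyde 6 is α-quaternary and may be mismatched with the auxiliary or react slowly. The fallback takes the 2,3-oxirane from an allylic alcohol instead; it sets out from 3 and returns at 14.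
- n-BuLi gives the lithium acetylide F11, which adds to paraformaldehyde to give the propargylic alcohol F12. Lindlar hydrogenation gives the (Z)-allylic alcohol F13.
- Stoichiometric Ti(OiPr)4/D-(−)-DIPT/t-BuOOH (Sharpless, 2R sense) gives the bis-epoxy alcohol F14, and TEMPO/PhI(OAc)2 gives 14.

**Further compounds**
F1 | step 27 | West alcohol (17 without TBS) | I/C(C(=O)OC)=C\[C@H]1O[C@H]1[C@]1(C)O[C@@H]1CO
F2 | step 27 | West epoxy aldehyde | I/C(C(=O)OC)=C\[C@H]1O[C@H]1[C@]1(C)O[C@@H]1C=O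
F3 | step 27 | East (Z)-allyl bromide | BrC/C(C(=O)OC)=C\[C@H](O[Si](C)(C)C(C)(C)C)CO[Si](CC)(CC)CC
F4 | step 27 | 6-epi hydroxy ester (C6 opposite to the target, C7 as in the target) | I/C(C(=O)OC)=C\[C@H]1O[C@H]1[C@]1(C)O[C@@H]1[C@H](O)[C@H](C(=C)C(=O)OC)[C@H](O[Si](C)(C)C(C)(C)C)CO[Si](CC)(CC)CC
F5 | step 27 | C6 triflate of F4 | I/C(C(=O)OC)=C\[C@H]1O[C@H]1[C@]1(C)O[C@@H]1[C@H](OS(=O)(=O)C(F)(F)F)[C@H](C(=C)C(=O)OC)[C@H](O[Si](C)(C)C(C)(C)C)CO[Si](CC)(CC)CC
F6 | step 27 | trans-lactone (C6 and C7 as in the target) | I/C(C(=O)OC)=C\[C@H]1O[C@H]1[C@]1(C)O[C@@H]1[C@H]1OC(=O)C(=C)[C@@H]1[C@H](O[Si](C)(C)C(C)(C)C)CO[Si](CC)(CC)CC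
F7 | step 27 | C9 aldehyde | I/C(C(=O)OC)=C\[C@H]1O[C@H]1[C@]1(C)O[C@@H]1[C@H]1OC(=O)C(=C)[C@@H]1[C@H](O[Si](C)(C)C(C)(C)C)C=O
F8 | step 27 | macrocyclic 9-alcohol | C=C1C(=O)O[C@H]2[C@H]1[C@H](O[Si](C)(C)C(C)(C)C)[C@H](O)/C(C(=O)OC)=C\[C@H]1O[C@H]1[C@]1(C)O[C@H]21
F9 | step 22 | β-silyloxy phosphonate (C7 and C10 epimers) | C=C(C(=O)OC)C(O[Si](CC)(CC)CC)[C@H](O[Si](C)(C)C(C)(C)C)[C@H](O[Si](C)(C)C)C(C(=O)OC)P(=O)(OC)OC
F10 | step 22 | 9-O-TMS enoate | C=C(C(=O)OC)C(O[Si](CC)(CC)CC)[C@H](O[Si](C)(C)C(C)(C)C)[C@H](O[Si](C)(C)C)/C(C(=O)OC)=C\[C@H]1O[C@H]1[C@]1(C)O[C@@H]1CO[Si](C)(C)C(C)(C)C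
F11 | step 6 | lithium acetylide of 3 | [Li]C#C[C@]1(C)O[C@@H]1CO[Si](C)(C)C(C)(C)C
F12 | step 6 | propargylic alcohol, 3-[(2S,3R)-3-(TBSO-methyl)-2-methyloxiran-2-yl]prop-2-yn-1-ol | OCC#C[C@]1(C)O[C@@H]1CO[Si](C)(C)C(C)(C)C
F13 | step 6 | (Z)-allylic alcohol, (2Z)-3-[(2S,3R)-3-(TBSO-methyl)-2-methyloxiran-2-yl]prop-2-en-1-ol | OC/C=C\[C@]1(C)O[C@@H]1CO[Si](C)(C)C(C)(C)C
F14 | step 6 | bis-epoxy alcohol, [(2R,3R)-3-{(2R,3R)-3-(TBSO-methyl)-2-methyloxiran-2-yl}oxiran-2-yl]methanol | OC[C@H]1O[C@H]1[C@]1(C)O[C@@H]1CO[Si](C)(C)C(C)(C)C
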